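## Structural features

The target, 5,7-dihydroxy-2-[3-hydroxy-4-methoxy-5-(3-methylbut-2-enyl)phenyl]-8-(3-methylbut-2-enyl)-4H-chromen-4-one, is a flavone. Ring A (a phloroglucinol-type benzene) is fused along C4a–C8a to ring C (a 4-pyranone), and ring B is attached to C2 by one C–C bond. There is no stereocentre and no stereogenic alkene, so every problem is one of position, not of space. Ring A carries hydroxyls at C5 and C7 and a prenyl group at C8, the carbon between C7 and the O1-bearing C8a. Ring B carries three neighbouring substituents: 3'-OH, 4'-OMe and 5'-prenyl. The fragile parts are the two trisubstituted alkenes (the 8-prenyl group lies ortho to the 7-hydroxyl and can close to a dimethylchroman under acid) and the electron-rich free phenols. The real difficulty is regiochemical: prenyl at C8 and not C6, the OH/OMe/prenyl order on ring B, and a ring C closure mild enough for acetals and alkenes. The key step uses the fact that C3 and C4 are neighbours in ring C. Once O1–C2 exists as an enol ether, C3 (a bromine-bearing vinyl carbon) and C4 (the formyl carbon on C4a of ring A) lie cis to each other across O1–C2.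

## Logic of the disconnections

17 ⇒ 16. The three aryl O–CH2OCH3 bonds are cut. The phenols must be masked through a hot carbonate step, low-valent metals and an oxidation; methoxymethyl ethers tolerate all of these and leave under mild acid. Nothing is gained in skeleton, but every earlier step runs on neutral ethers. The demand is an acid step gentle enough for two prenyl groups, one of them next to a phenol that is being set free.

16 ⇒ 15. No skeletal bond is cut; the C4 carbonyl is taken back to a secondary carbinol. This allows C3–C4 to be made by a carbonyl addition. The demand is an oxidant selective for a doubly activated alcohol, applied to a compound that ionises easily.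

15 ⇒ 14. The C3–C4 bond is cut, which opens ring C. Both carbons become electrophiles, a vinyl bromide carbon and a formyl carbon, so the two arenes are now joined only through the O1–C2 enol ether. The forward step has to reverse the polarity of C3 reductively, keep the metal cis to the aryloxy oxygen, and add to the aldehyde before the aryloxide is lost.

14 ⇒ 6 + 13. The O1–C2 bond is cut. This divides the molecule into a ring A phenol-aldehyde and a ring B haloalkyne of similar size, and the forward addition sets the bromine at C3 and the alkene geometry in the same event. The demands are attack of oxygen at the aryl-bearing alkyne carbon, anti addition, and enough nucleophilicity from a hindered, hydrogen-bonded phenol.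

13 ⇒ 12 ⇒ 11. The C2≡C3 unit is taken back to a formyl group: C3 and its bromine come from a one-carbon reagent, and C2 is the formyl carbon of 11. This reduces the alkyne to an ordinary benzaldehyde. The demand is homologation and elimination without organolithium reagents and without acid, so that the bromine, the acetal and the prenyl group persist.

11 ⇒ 9 + 10. The C5'–CH2 bond is cut. The bromine already present in the commercial ring B aldehyde marks this carbon, so no regiochemical decision is needed. The demand is a cross-coupling that delivers the allylic group at its unsubstituted terminus and tolerates an aldehyde.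

9 ⇒ 8 ⇒ 7. The O–CH2 bond of the acetal and the O–CH3 bond are cut, leading to a commercial bromocatechol aldehyde. The demand is alkylation of only the hydroxyl para to the formyl group in the first forward step.

6 ⇒ 5 ⇒ 4 ⇒ 2 + 3. The C8–CH2 bond (C3–CH2 of the benzaldehyde) is cut by a retro-[3,3] shift that puts the C5 unit on the neighbouring oxygen, the alkene is taken back to an alkyne, and the tertiary O–C bond is cut. The hydroxyl freed in the forward shift is then, by construction, the one next to the prenyl group, so no later discrimination between two ortho hydroxyls is needed. The demand is O-alkylation of a chelated phenol by a tertiary electrophile and a shift to the single open ortho carbon.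

2 ⇒ 1. Two O–CH2 bonds are cut. The hydrogen bond to the formyl group in 1 leaves one ortho hydroxyl unreactive, so the forward step needs only control of stoichiometry.

## Other disconnections considered

Alternative 1: The cut is at both aryl–CH2 bonds, C8–CH2 and C5'–CH2. The forward key step is purely thermal: the bis-ether A1 (prenyl on O5, 1,1-dimethylallyl on O4') is heated in N,N-diethylaniline and should give A2 by an ortho-Claisen shift on ring B and a Claisen-then-Cope sequence on ring A.
- In its favour: the flavone core can be built first from simple unprenylated partners, and no tin, chromium or palladium is needed. On ring B, C3' is blocked, so the tertiary allyl ether can deliver prenyl only to C5'. On this point the alternative is the better plan, because a reagent-free shift replaces the cross-coupling of step 6.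
- Against it here: A1 needs two different allyl groups on two different oxygens. One of them, O5, is the hydrogen-bonded and least reactive hydroxyl; the other carries a tertiary ether that ionises easily. On ring A the first shift places a 1,1-dimethylallyl group on C6, and whether it moves on to C8 or simply enolises is decided by relative rates, not by structure. Temperatures near 200 °C are hard on acetals and on ortho-prenylphenols. A2 still needs selective methylation at O4' and deprotection.
- Comparison: in structure, the chosen plan fixes C8 through a single open ortho carbon, whereas the alternative depends on the partition of a dienone. In mechanism, both use sigmatropic shifts for ring A. In step count the alternative is probably equal or slightly shorter, at the price of two regiochemical uncertainties late in the route.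

Alternative 2: Three ring A bonds are cut (C4a–C5, C5–C6, C7–C8), so ring A is built onto a preformed 2-aryl-4-pyranone. In the forward step, irradiation of the diazo ketone A3 with the silyloxyalkyne A4 should trigger a Wolff rearrangement to a vinylketene, a [2+2] addition to the alkyne, 4π opening and 6π closure, giving A5 after tautomerisation.
- In its favour: every ring A substituent is placed by connectivity. The diazo carbon becomes C8 with its prenyl group, the ketene carbon becomes C5 with a free hydroxyl, and the silyloxy carbon becomes C7. No C6/C8 question arises, so on ring A regiochemistry it is the better plan. The end game is a single fluoride deprotection, one step shorter and free of acid, which is also better than steps 11 and 12.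
- Against it here: A3 is a demanding compound, a pyranone bearing an α-diazo ketone with a methylene next to the diazo carbon. Such carbenes can undergo a 1,2-hydrogen shift instead of rearranging. The pyranone absorbs in the same region and has photochemistry of its own. The ketene can be intercepted by the prenyl alkenes, and A4 is sensitive to hydrolysis.
- Comparison: in mechanism, a cascade of four pericyclic events must each outrun a side path, against one metal-mediated bond formation in the chosen plan. In step count, the gain at the end would most likely be lost in a longer preparation of A3 than the nine steps leading to 14.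

Alternative 3: The cut is at C4–C4a. In the forward step the acid A6, as its mixed trifluoroacetic anhydride buffered with 2,6-di-tert-butylpyridine, should acylate C4a in a Friedel–Crafts closure to give A7, which is the same compound as 16.
- In its favour: ring C arrives at the ketone oxidation level, so there is no labile carbinol and no oxidation. In redox economy and in the number of steps after ring closure it is the better plan. The phenol A8, which would be added to the propiolate A9, has no formyl group and is a stronger nucleophile than 6; this is also better. C4a is the only free ortho carbon of the aryloxy ring, so the ring-closure regiochemistry is equal.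
- Against it here: the anhydride releases trifluoroacetic acid and strong acylating species in the presence of three acetals and two nucleophilic alkenes. The addition of A8 to A9 is expected to give both alkene geometries, and only the Z acid can close. A8 raises the same problem as 6 (the free hydroxyl must be the one next to the prenyl group) without a formyl group to help, and a saponification is added.
- Comparison: the total count is about the same. The chosen plan closes ring C under neutral, reductive conditions that suit the protecting groups better, and pays for this with one oxidation and a sensitive intermediate.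

Key step: step 10

Remark on the chemistry: in 3-bromo-4,5-dihydroxybenzaldehyde C3 carries bromine, so the methoxymethyl group of ring B is placed on the 5-hydroxyl (C3' of the flavone) and the methyl group on the 4-hydroxyl.

Remark on the chemistry: the ring A prenyl group is delivered by a Claisen shift from the oxygen that becomes O1, so the free hydroxyl of 6 is next to the prenyl group by construction; skeleton and protecting groups of 14 are kept as drawn.

Remark on the chemistry: 15 is the carbinol base of a flavylium ion; it is assumed to survive a base-buffered work-up long enough to be oxidised as crude material.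

## Steps

Step 1
Reactants: 1 2,4,6-trihydroxybenzaldehyde
Product: 2 2-hydroxy-4,6-bis(methoxymethoxy)benzaldehyde
Conditions: MOMCl (2.2 equiv), i-Pr2NEt, CH2Cl2, 0 °C to rt
Reagents that add atoms: chloromethyl methyl ether (MOMCl), COCCl
Why: Williamson-type O-alkylation caps the para hydroxyl and one of the two equivalent ortho hydroxyls; the remaining ortho hydroxyl is held in a hydrogen bond to the formyl group and should stay free, so only the stoichiometry has to be controlled.

Step 2
Reactants: 2 2-hydroxy-4,6-bis(methoxymethoxy)benzaldehyde; 3 3-chloro-3-methylbut-1-yne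
Product: 4 4,6-bis(methoxymethoxy)-2-[(2-methylbut-3-yn-2-yl)oxy]benzaldehyde
Conditions: 3 (1.5 equiv), DBU, CuCl2·2H2O (1 mol%), MeCN, 0 °C to rt
Reagents that add atoms: none
Why: Copper-catalysed propargylic etherification: the copper acetylide of 3 ionises to a copper allenylidene that the phenoxide captures at the tertiary carbon, a path less sensitive to hindrance than direct displacement; 2 has one free hydroxyl, so no site selectivity is required.

Step 3
Reactants: 4 4,6-bis(methoxymethoxy)-2-[(2-methylbut-3-yn-2-yl)oxy]benzaldehyde
Product: 6 2-hydroxy-4,6-bis(methoxymethoxy)-3-(3-methylbut-2-en-1-yl)benzaldehyde, via 1,1-dimethylallyl ether 5 (not isolated)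
Conditions: H2 (1 atm), Pd/CaCO3 (Pb-poisoned), quinoline, toluene, rt; filter; then 120 °C
Reagents that add atoms: none
Why: Semi-hydrogenation of the terminal alkyne gives 5, which on heating undergoes an aromatic Claisen rearrangement ([3,3]) to the only ortho carbon bearing hydrogen (the other carries the formyl group); enolisation gives the prenyl phenol, whose hydroxyl now lies between prenyl and formyl and is the future O1.

Step 4
Reactants: 7 3-bromo-4,5-dihydroxybenzaldehyde
Product: 8 3-bromo-5-hydroxy-4-methoxybenzaldehyde
Conditions: MeI (1.05 equiv), Li2CO3, DMF, 40 °C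
Reagents that add atoms: iodomethane (MeI), CI
Why: Williamson ether synthesis under acidity control: the 4-hydroxyl, para to the formyl group and ortho to bromine, is the more acidic of the catechol pair, so a weak base and a limiting amount of MeI should methylate only that oxygen.

Step 5
Reactants: 8 3-bromo-5-hydroxy-4-methoxybenzaldehyde
Product: 9 3-bromo-4-methoxy-5-(methoxymethoxy)benzaldehyde
Conditions: MOMCl (1.3 equiv), i-Pr2NEt, CH2Cl2, 0 °C to rt
Reagents that add atoms: chloromethyl methyl ether (MOMCl), COCCl
Why: Routine O-alkylation of the one remaining phenol; the acetal is needed because a free ring B phenol would compete as a nucleophile in step 9.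

Step 6
Reactants: 9 3-bromo-4-methoxy-5-(methoxymethoxy)benzaldehyde; 10 tributyl(3-methylbut-2-en-1-yl)stannane
Product: 11 4-methoxy-3-(methoxymethoxy)-5-(3-methylbut-2-en-1-yl)benzaldehyde
Conditions: 10 (1.3 equiv), Pd(PPh3)4 (5 mol%), DMF, 100 °C; aq. KF work-up
Reagents that add atoms: none
Why: Stille cross-coupling: zerovalent palladium inserts into the aryl C–Br bond, the allylic stannane transmetalates, and reductive elimination at the less substituted allyl terminus should give the linear prenyl arene; aldehyde and acetal are inert to these neutral conditions.

Step 7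
Reactants: 11 4-methoxy-3-(methoxymethoxy)-5-(3-methylbut-2-en-1-yl)benzaldehyde
Product: 12 5-(2,2-dibromoethenyl)-2-methoxy-1-(methoxymethoxy)-3-(3-methylbut-2-en-1-yl)benzene
Conditions: CBr4 (2 equiv), PPh3 (4 equiv), Et3N, CH2Cl2, 0 °C
Reagents that add atoms: tetrabromomethane, BrC(Br)(Br)Br
Why: Corey–Fuchs dibromo-olefination, a Wittig reaction of Ph3P=CBr2 made in the flask; the added carbon is the future C3, and Et3N keeps the medium free of HBr so that the acetal and the prenyl alkene are spared.

Step 8
Reactants: 12 5-(2,2-dibromoethenyl)-2-methoxy-1-(methoxymethoxy)-3-(3-methylbut-2-en-1-yl)benzene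
Product: 13 5-(bromoethynyl)-2-methoxy-1-(methoxymethoxy)-3-(3-methylbut-2-en-1-yl)benzene
Conditions: DBU (3 equiv), DMSO, 15 °C
Reagents that add atoms: none
Why: Anti E2 loss of HBr (vinylic hydrogen and the trans bromine are antiperiplanar) gives the 1-bromoalkyne; an amidine base is used because an organolithium would also exchange the second bromine.

Step 9
Reactants: 6 2-hydroxy-4,6-bis(methoxymethoxy)-3-(3-methylbut-2-en-1-yl)benzaldehyde; 13 5-(bromoethynyl)-2-methoxy-1-(methoxymethoxy)-3-(3-methylbut-2-en-1-yl)benzene
Product: 14 2-({(Z)-2-bromo-1-[4-methoxy-3-(methoxymethoxy)-5-(3-methylbut-2-en-1-yl)phenyl]ethenyl}oxy)-4,6-bis(methoxymethoxy)-3-(3-methylbut-2-en-1-yl)benzaldehyde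
Conditions: 13 (1.3 equiv), Cs2CO3 (2 equiv), DMF, 100 °C
Reagents that add atoms: none
Why: Base-mediated hydrophenoxylation of a 1-bromoalkyne, a known reaction of salicylaldehyde-type phenols: the phenoxide attacks the aryl-bearing alkyne carbon so that the negative charge rests on the bromine-bearing carbon, and the vinyl anion, formed anti to the incoming oxygen, is protonated with retention. Bromine therefore ends cis to the aryloxy group (Z).

Step 10
Reactants: 14 2-({(Z)-2-bromo-1-[4-methoxy-3-(methoxymethoxy)-5-(3-methylbut-2-en-1-yl)phenyl]ethenyl}oxy)-4,6-bis(methoxymethoxy)-3-(3-methylbut-2-en-1-yl)benzaldehyde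
Product: 15 rac-5,7-bis(methoxymethoxy)-2-[4-methoxy-3-(methoxymethoxy)-5-(3-methylbut-2-en-1-yl)phenyl]-8-(3-methylbut-2-en-1-yl)-4H-chromen-4-ol
Conditions: CrCl2 (5 equiv), NiCl2 (5 mol%), degassed DMF, rt; aq. potassium sodium tartrate/NaHCO3 work-up, crude product used at once
Reagents that add atoms: none
Why: Intramolecular Nozaki–Hiyama–Kishi reaction: CrCl2 reduces NiCl2 to zerovalent nickel, which inserts into the C3–Br bond with retention; transmetalation to trivalent chromium gives a vinylchromium dichloride and returns divalent nickel to the cycle, and the vinylchromium adds to the formyl carbon C4. The closest known reaction type is the chromium/nickel-mediated cyclisation of vinyl halides onto aldehydes to cyclic allylic alcohols. Ring C closes in a 6-exo-trig mode, the attacked C=O lying outside the new ring O1–C2–C3–C4–C4a–C8a. C4 is the only new stereocentre; nothing controls it, both faces of the formyl group are open, and the racemate is acceptable because step 11 removes the centre. The step needs bromine cis to the aryloxy oxygen, which the anti addition of step 9 and the retentive metal exchanges secure, and it needs activation of one C–halogen bond only, which is the single one left in 14. It also needs addition to be faster than loss of aryloxide from the β-aryloxyvinyl metal: the carbon–chromium bond is largely covalent, the aryloxide sits syn to the metal (a poor geometry for elimination), and the aldehyde is held within reach. The reagent is neutral and non-basic, so acetals, prenyl alkenes and the enol ether should pass unchanged; the chromium alkoxide is released near pH 8 because the product ionises readily to a flavylium ion.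

Step 11
Reactants: 15 rac-5,7-bis(methoxymethoxy)-2-[4-methoxy-3-(methoxymethoxy)-5-(3-methylbut-2-en-1-yl)phenyl]-8-(3-methylbut-2-en-1-yl)-4H-chromen-4-ol
Product: 16 5,7-bis(methoxymethoxy)-2-[4-methoxy-3-(methoxymethoxy)-5-(3-methylbut-2-en-1-yl)phenyl]-8-(3-methylbut-2-en-1-yl)-4H-chromen-4-one
Conditions: activated MnO2 (15 equiv), K2CO3, CH2Cl2, rt
Reagents that add atoms: none
Why: MnO2 oxidation of an alcohol that is both allylic and benzylic; the product is the fully conjugated 4-pyranone, the stereocentre disappears, and solid carbonate keeps the suspension basic so that the carbinol is oxidised before it can ionise.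

Step 12
Reactants: 16 5,7-bis(methoxymethoxy)-2-[4-methoxy-3-(methoxymethoxy)-5-(3-methylbut-2-en-1-yl)phenyl]-8-(3-methylbut-2-en-1-yl)-4H-chromen-4-one
Product: 17 5,7-dihydroxy-2-[3-hydroxy-4-methoxy-5-(3-methylbut-2-en-1-yl)phenyl]-8-(3-methylbut-2-en-1-yl)-4H-chromen-4-one
Conditions: aq. HCl (3 M), MeOH, 40 °C
Reagents that add atoms: none
Why: Acid-catalysed acetal exchange with methanol frees the three phenols as dimethoxymethane; dilute acid at mild temperature is the usual way to unmask prenylated flavonoids, and the aryl methyl ether is not affected.

## Compound list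

1 | 2,4,6-trihydroxybenzaldehyde | O=Cc1c(O)cc(O)cc1O | starting material
2 | 2-hydroxy-4,6-bis(methoxymethoxy)benzaldehyde | O=Cc1c(O)cc(OCOC)cc1OCOC | intermediate
3 | 3-chloro-3-methylbut-1-yne | CC(C)(Cl)C#C | starting material
4 | 4,6-bis(methoxymethoxy)-2-[(2-methylbut-3-yn-2-yl)oxy]benzaldehyde | O=Cc1c(OC(C)(C)C#C)cc(OCOC)cc1OCOC | intermediate
5 | 4,6-bis(methoxymethoxy)-2-[(2-methylbut-3-en-2-yl)oxy]benzaldehyde (not isolated) | O=Cc1c(OC(C)(C)C=C)cc(OCOC)cc1OCOC | intermediate
6 | 2-hydroxy-4,6-bis(methoxymethoxy)-3-(3-methylbut-2-en-1-yl)benzaldehyde | O=Cc1c(O)c(CC=C(C)C)c(OCOC)cc1OCOC | intermediate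
7 | 3-bromo-4,5-dihydroxybenzaldehyde | O=Cc1cc(O)c(O)c(Br)c1 | starting material
8 | 3-bromo-5-hydroxy-4-methoxybenzaldehyde | COc1c(O)cc(C=O)cc1Br | intermediate
9 | 3-bromo-4-methoxy-5-(methoxymethoxy)benzaldehyde | COCOc1cc(C=O)cc(Br)c1OC | intermediate
10 | tributyl(3-methylbut-2-en-1-yl)stannane | CCCC[Sn](CCCC)(CCCC)CC=C(C)C | starting material
11 | 4-methoxy-3-(methoxymethoxy)-5-(3-methylbut-2-en-1-yl)benzaldehyde | COCOc1cc(C=O)cc(CC=C(C)C)c1OC | intermediate
12 | 5-(2,2-dibromoethenyl)-2-methoxy-1-(methoxymethoxy)-3-(3-methylbut-2-en-1-yl)benzene | COCOc1cc(C=C(Br)Br)cc(CC=C(C)C)c1OC | intermediate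
13 | 5-(bromoethynyl)-2-methoxy-1-(methoxymethoxy)-3-(3-methylbut-2-en-1-yl)benzene | COCOc1cc(C#CBr)cc(CC=C(C)C)c1OC | intermediate
14 | 2-({(Z)-2-bromo-1-[4-methoxy-3-(methoxymethoxy)-5-(3-methylbut-2-en-1-yl)phenyl]ethenyl}oxy)-4,6-bis(methoxymethoxy)-3-(3-methylbut-2-en-1-yl)benzaldehyde | Br/C=C(/c1cc(OCOC)c(OC)c(CC=C(C)C)c1)Oc1c(CC=C(C)C)c(OCOC)cc(OCOC)c1C=O | intermediate
15 | rac-5,7-bis(methoxymethoxy)-2-[4-methoxy-3-(methoxymethoxy)-5-(3-methylbut-2-en-1-yl)phenyl]-8-(3-methylbut-2-en-1-yl)-4H-chromen-4-ol (racemic at C4) | OC1C=C(c2cc(OCOC)c(OC)c(CC=C(C)C)c2)Oc2c(CC=C(C)C)c(OCOC)cc(OCOC)c21 | intermediate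
16 | 5,7-bis(methoxymethoxy)-2-[4-methoxy-3-(methoxymethoxy)-5-(3-methylbut-2-en-1-yl)phenyl]-8-(3-methylbut-2-en-1-yl)-4H-chromen-4-one | COc1c(OCOC)cc(-c2cc(=O)c3c(OCOC)cc(OCOC)c(CC=C(C)C)c3o2)cc1CC=C(C)C | intermediate
17 | 5,7-dihydroxy-2-[3-hydroxy-4-methoxy-5-(3-methylbut-2-en-1-yl)phenyl]-8-(3-methylbut-2-en-1-yl)-4H-chromen-4-one | COc1c(O)cc(-c2cc(=O)c3c(O)cc(O)c(CC=C(C)C)c3o2)cc1CC=C(C)C | target

## Step count and least certain steps

Total step count: 12. Longest linear sequence: 9 steps (7 to 17 through steps 4 to 12); the ring A branch (steps 1 to 3) joins at step 9.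

Step 10 (key step). Most likely to go wrong:
- loss of the aryloxide from the β-aryloxyvinyl metal intermediate, which would cleave O1–C2 again;
- protodemetalation, if addition to the hindered, electron-rich formyl group is slow;
- ionisation of the product carbinol to the flavylium ion during a work-up that is acidic from chromium salts.

Fallback: from 14, Pd(PPh3)4 with the biaryl phosphine XPhos and K2CO3 in 1,4-dioxane at 100 °C, a known palladium-catalysed acylation of vinyl bromides by aldehydes. Zerovalent palladium inserts into C3–Br, the vinylpalladium adds to the formyl group, and β-hydride elimination from the palladium alkoxide should give the ketone directly. The route is rejoined at 16; 15 and step 11 are left out, and no new compound is made (F0).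

Step 9. Most likely to go wrong: slow addition of a phenoxide that is hindered on both sides and weakened by conjugation with the formyl group, so that the bromoalkyne is consumed by base-induced decomposition or coupling with itself before it is captured.

Fallback: setting out from 12 and 6, ring C is closed through O1–C2 instead.
- 12 with n-BuLi (2.1 equiv, THF, −78 °C) gives lithium [4-methoxy-3-(methoxymethoxy)-5-(3-methylbut-2-en-1-yl)phenyl]ethynide F1.
- F1 is added to 6 that has first been deprotonated at the phenol with LiN(SiMe3)2, giving the racemic propargylic alcohol 2-{1-hydroxy-3-[4-methoxy-3-(methoxymethoxy)-5-(3-methylbut-2-en-1-yl)phenyl]prop-2-yn-1-yl}-3,5-bis(methoxymethoxy)-6-(3-methylbut-2-en-1-yl)phenol F2.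
- MnO2 in CH2Cl2 oxidises F2 to the ynone 1-[2-hydroxy-4,6-bis(methoxymethoxy)-3-(3-methylbut-2-en-1-yl)phenyl]-3-[4-methoxy-3-(methoxymethoxy)-5-(3-methylbut-2-en-1-yl)phenyl]prop-2-yn-1-one F3.
- The phenol of F3 should add to the alkyne in a 6-endo-dig conjugate addition (K2CO3, acetone, or catalytic DMAP in DMF), a known way to flavones.

The route is rejoined at 16.

Step 2. Most likely to go wrong: O-alkylation of the chelated, hindered phenoxide is outrun by consumption of the tertiary propargylic chloride through elimination or self-condensation of the copper allenylidene.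

Fallback: from 1, direct C-alkylation with 1-bromo-3-methylbut-2-ene (DBU, THF, rt) gives 2,4,6-trihydroxy-3-(3-methylbut-2-en-1-yl)benzaldehyde F4. MOMCl (2.1 equiv) and i-Pr2NEt in CH2Cl2 at 0 °C should then etherify the 4- and 6-hydroxyls and leave the hydroxyl wedged between prenyl and formyl, which rejoins the route at 6. This is shorter, but it depends on mono-C-alkylation of an ambident nucleophile and on steric discrimination between the two ortho hydroxyls.

Step 6. Most likely to go wrong: allylic transposition at palladium, delivering the 1,1-dimethylallyl isomer, or migration of the double bond into conjugation with the ring through a palladium hydride.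

Fallback: from 9, Stille coupling with allyltributylstannane (Pd(PPh3)4, toluene, 100 °C) gives 4-methoxy-3-(methoxymethoxy)-5-(prop-2-en-1-yl)benzaldehyde F5, for which transposition changes nothing. Cross-metathesis of F5 with an excess of 2-methylbut-2-ene (second-generation Grubbs catalyst, CH2Cl2, 40 °C) then builds the trisubstituted alkene and rejoins the route at 11.

Step 12. Most likely to go wrong: acid-promoted cyclisation of the 8-prenyl group onto the 7-hydroxyl as it is set free, or Markovnikov addition of methanol or HCl to the trisubstituted alkenes, both driven by protonation of the alkene in a protic acid.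

Fallback: from 16, the acetals are removed without protic acid by transacetalisation to a thiol, with ZnBr2 and propane-1-thiol in CH2Cl2 at 0 °C. The Lewis acid activates the acetal oxygen and the thiol captures the methoxymethyl cation, so the alkenes are never exposed to a strong Brønsted acid. The route is rejoined at 17 and no new compound is made (F0).

## Further compounds

F0 | step 10 | none | none
F1 | step 9 | lithium [4-methoxy-3-(methoxymethoxy)-5-(3-methylbut-2-en-1-yl)phenyl]ethynide | [Li]C#Cc1cc(OCOC)c(OC)c(CC=C(C)C)c1
F2 | step 9 | rac-2-{1-hydroxy-3-[4-methoxy-3-(methoxymethoxy)-5-(3-methylbut-2-en-1-yl)phenyl]prop-2-yn-1-yl}-3,5-bis(methoxymethoxy)-6-(3-methylbut-2-en-1-yl)phenol | OC(C#Cc1cc(OCOC)c(OC)c(CC=C(C)C)c1)c1c(O)c(CC=C(C)C)c(OCOC)cc1OCOC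
F3 | step 9 | 1-[2-hydroxy-4,6-bis(methoxymethoxy)-3-(3-methylbut-2-en-1-yl)phenyl]-3-[4-methoxy-3-(methoxymethoxy)-5-(3-methylbut-2-en-1-yl)phenyl]prop-2-yn-1-one | O=C(C#Cc1cc(OCOC)c(OC)c(CC=C(C)C)c1)c1c(O)c(CC=C(C)C)c(OCOC)cc1OCOC
F4 | step 2 | 2,4,6-trihydroxy-3-(3-methylbut-2-en-1-yl)benzaldehyde | O=Cc1c(O)cc(O)c(CC=C(C)C)c1O
F5 | step 6 | 4-methoxy-3-(methoxymethoxy)-5-(prop-2-en-1-yl)benzaldehyde | COCOc1cc(C=O)cc(CC=C)c1OC
F0 | step 12 | none | none
A1 | alternative 1 | 7-(methoxymethoxy)-2-{3-(methoxymethoxy)-4-[(2-methylbut-3-en-2-yl)oxy]phenyl}-5-[(3-methylbut-2-en-1-yl)oxy]-4H-chromen-4-one | O=c1cc(-c2ccc(OC(C)(C)C=C)c(OCOC)c2)oc2cc(OCOC)cc(OCC=C(C)C)c12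
A2 | alternative 1 | 5-hydroxy-2-[4-hydroxy-3-(methoxymethoxy)-5-(3-methylbut-2-en-1-yl)phenyl]-7-(methoxymethoxy)-8-(3-methylbut-2-en-1-yl)-4H-chromen-4-one | Oc1c(OCOC)cc(-c2cc(=O)c3c(O)cc(OCOC)c(CC=C(C)C)c3o2)cc1CC=C(C)C
A3 | alternative 2 | 2-diazo-1-{6-[4-methoxy-3-(3-methylbut-2-en-1-yl)-5-(triisopropylsilyloxy)phenyl]-4-oxo-4H-pyran-2-yl}-5-methylhex-4-en-1-one | [N-]=[N+]=C(CC=C(C)C)C(=O)c1cc(=O)cc(-c2cc(O[Si](C(C)C)(C(C)C)C(C)C)c(OC)c(CC=C(C)C)c2)o1
A4 | alternative 2 | (triisopropylsilyloxy)ethyne | C#CO[Si](C(C)C)(C(C)C)C(C)C
A5 | alternative 2 | 5-hydroxy-2-[4-methoxy-3-(3-methylbut-2-en-1-yl)-5-(triisopropylsilyloxy)phenyl]-8-(3-methylbut-2-en-1-yl)-7-(triisopropylsilyloxy)-4H-chromen-4-one | COc1c(O[Si](C(C)C)(C(C)C)C(C)C)cc(-c2cc(=O)c3c(O)cc(O[Si](C(C)C)(C(C)C)C(C)C)c(CC=C(C)C)c3o2)cc1CC=C(C)C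
A6 | alternative 3 | (Z)-3-[3,5-bis(methoxymethoxy)-2-(3-methylbut-2-en-1-yl)phenoxy]-3-[4-methoxy-3-(methoxymethoxy)-5-(3-methylbut-2-en-1-yl)phenyl]prop-2-enoic acid | OC(=O)/C=C(/c1cc(OCOC)c(OC)c(CC=C(C)C)c1)Oc1cc(OCOC)cc(OCOC)c1CC=C(C)C
A7 | alternative 3 | 5,7-bis(methoxymethoxy)-2-[4-methoxy-3-(methoxymethoxy)-5-(3-methylbut-2-en-1-yl)phenyl]-8-(3-methylbut-2-en-1-yl)-4H-chromen-4-one | COc1c(OCOC)cc(-c2cc(=O)c3c(OCOC)cc(OCOC)c(CC=C(C)C)c3o2)cc1CC=C(C)C
A8 | alternative 3 | 3,5-bis(methoxymethoxy)-2-(3-methylbut-2-en-1-yl)phenol | Oc1cc(OCOC)cc(OCOC)c1CC=C(C)C
A9 | alternative 3 | ethyl 3-[4-methoxy-3-(methoxymethoxy)-5-(3-methylbut-2-en-1-yl)phenyl]prop-2-ynoate | CCOC(=O)C#Cc1cc(OCOC)c(OC)c(CC=C(C)C)c1
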